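**Target:** 4-[(2R,3R,4R)-4-(4-hydroxy-3,5-dimethoxybenzyl)-3-methyltetrahydrofuran-2-yl]-2-methoxyphenol. The ring is 2-aryl / 3-methyl / 4-benzyl, with 2,3-trans and 3,4-trans relationships (all-trans).

**Assumption:** O-benzylsyringaldehyde (1) and 4-benzyloxy-3-methoxybromobenzene (7) are bought as catalogue items. If not in stock, each is one BnBr/K2CO3 step from syringaldehyde or 4-bromoguaiacol.

## Retrosynthetic overview

1. Target ⇒ bis-benzyl ether by global O-debenzylation. Both arenes are purchased, so the oxolane is the only ring to build.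
2. C2–H ⇒ cyclic hemiketal by oxocarbenium reduction (sets C2). C2–aryl ⇒ aryllithium plus trans-α-methyl-β-benzyl-γ-butyrolactone.
3. C3–CH3 ⇒ enolate methylation of the (R)-β-benzylbutyrolactone, anti to the benzyl group (sets C3).
4. Lactone ⇒ (R)-2-benzylsuccinate half-ester ⇒ asymmetric hydrogenation (sets C4) of the Stobbe adduct of O-benzylsyringaldehyde and dimethyl succinate.
5. Ring order: the five-membered O-ring is formed once, as the lactone in step 3, and is kept intact to the end.

## Route

**Step 1**
Reactants: 1, 4-(benzyloxy)-3,5-dimethoxybenzaldehyde; 2, dimethyl succinate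
Product: 3, (E)-4-[4-(benzyloxy)-3,5-dimethoxyphenyl]-3-(methoxycarbonyl)but-3-enoic acid
Conditions: NaOMe (1.5 equiv), MeOH, reflux; then aq. HCl
Reagents that add atoms: dimethyl succinate (2), COC(=O)CCC(=O)OC
Why: In this Stobbe condensation the succinate enolate adds to the non-enolisable aldehyde, and the aldolate lactonises and opens irreversibly by E1cB to the (E)-alkylidene half-ester, which differentiates the two carboxyl groups (no stereocentre is formed).

**Step 2**
Reactants: 3
Product: 4, (3R)-4-[4-(benzyloxy)-3,5-dimethoxyphenyl]-3-(methoxycarbonyl)butanoic acid, i.e. the (R)-2-(arylmethyl)succinic acid 1-methyl ester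
Conditions: [Rh(cod)((S,S)-Et-DuPHOS)]BF4 (0.2 mol%), NaOMe (10 mol%), H2 (5 bar), MeOH, rt; check ee by chiral HPLC and upgrade by crystallising an amine salt if below 98%
Reagents that add atoms: none
Why: In this Rh(I)–bisphosphine asymmetric hydrogenation of an itaconate-type substrate, two-point binding of the alkene and β-carboxylate fixes the face, so the (S,S)-ligand (same facial sense as (S)-amino acids) gives the (R)-succinate that becomes C4, and homogeneous Rh leaves the O-benzyl ether untouched.

**Step 3**
Reactants: 4
Product: 5, (4R)-4-[4-(benzyloxy)-3,5-dimethoxybenzyl]dihydrofuran-2(3H)-one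
Conditions: KOH (1.0 equiv), EtOH; CaCl2/NaBH4, EtOH, 0 °C → rt; then 3 M HCl, rt
Reagents that add atoms: none (hydride only; MeOH and H2O are lost)
Why: In this chemoselective Ca(BH4)2 reduction the carboxylate salt is inert while the methyl ester goes to CH2OH, and acidification lactonises the γ-hydroxy acid, forming the O-ring without touching the stereocentre (still R).

**Step 4**
Reactants: 5
Product: 6, (3R,4R)-4-[4-(benzyloxy)-3,5-dimethoxybenzyl]-3-methyldihydrofuran-2(3H)-one (trans)
Conditions: LiHMDS (1.05 equiv), THF, −78 °C; MeI (3 equiv), −78 → −40 °C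
Reagents that add atoms: iodomethane, CI
Why: In this substrate-controlled enolate alkylation the planar lactone enolate is methylated on the face anti to the C4 benzyl group, setting C3 as R (trans, typically ≥10:1), with the minor cis isomer separable or convertible to trans with DBU.

**Step 5**
Reactants: 7, 1-(benzyloxy)-4-bromo-2-methoxybenzene; 6
Product: 8, (3R,4R)-2-[4-(benzyloxy)-3-methoxyphenyl]-4-[4-(benzyloxy)-3,5-dimethoxybenzyl]-3-methyltetrahydrofuran-2-ol (anomeric mixture, in equilibrium with the open γ-hydroxy aryl ketone; used crude)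
Conditions: 7 (1.4 equiv), n-BuLi (1.3 equiv), THF, −78 °C, 30 min; then 6, −78 °C; sat. NH4Cl at −78 °C
Reagents that add atoms: 1-(benzyloxy)-4-bromo-2-methoxybenzene (7, delivered as ArLi), COc1cc(Br)ccc1OCc1ccccc1
Why: Br/Li exchange is followed by 1,2-addition to the lactone, and the tetrahedral lithium alkoxide persists at −78 °C so addition stops at one aryl, leaving C3 and C4 unchanged (the C2 configuration here is irrelevant).

**Step 6**
Reactants: 8
Product: 9, (2R,3R,4R)-2-[4-(benzyloxy)-3-methoxyphenyl]-4-[4-(benzyloxy)-3,5-dimethoxybenzyl]-3-methyltetrahydrofuran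
Conditions: Et3SiH (5 equiv), BF3·OEt2 (2 equiv), CH2Cl2, −78 °C (no warmer than −40 °C); cold Et3N/NaHCO3 quench
Reagents that add atoms: none
Why: In this ionic reductive deoxygenation BF3 generates the aryl-stabilised five-membered oxocarbenium ion and silane attacks "inside" the envelope that holds C3-Me and C4-CH2Ar pseudo-equatorial, so H arrives syn to Me and anti to the benzyl, placing the aryl trans to the methyl (2R), which is also the thermodynamic isomer.

**Step 7**
Reactants: 9
Product: 10, target, 4-[(2R,3R,4R)-4-(4-hydroxy-3,5-dimethoxybenzyl)-3-methyltetrahydrofuran-2-yl]-2-methoxyphenol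
Conditions: H2 (1 atm), 10% Pd/C, EtOAc, rt, 1–3 h, stopped at full conversion (TLC/LC monitoring)
Reagents that add atoms: none
Why: Catalytic hydrogenolysis cleaves the two primary aryl benzyl ethers much faster than the hindered cyclic secondary benzylic C2–O bond under neutral, low-pressure conditions, and no stereocentre is touched.

## Compound list

| No. | Name | SMILES | Role |
|---|---|---|---|
| 1 | 4-(benzyloxy)-3,5-dimethoxybenzaldehyde | COc1cc(C=O)cc(OC)c1OCc1ccccc1 | starting material |
| 2 | dimethyl succinate | COC(=O)CCC(=O)OC | starting material |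
| 3 | (E)-Stobbe half-ester | COC(=O)/C(CC(=O)O)=C/c1cc(OC)c(OCc2ccccc2)c(OC)c1 | intermediate |
| 4 | (R)-2-(arylmethyl)succinic acid 1-methyl ester | COC(=O)[C@@H](CC(=O)O)Cc1cc(OC)c(OCc2ccccc2)c(OC)c1 | intermediate |
| 5 | (4R)-β-benzyl-γ-butyrolactone | O=C1OC[C@H](Cc2cc(OC)c(OCc3ccccc3)c(OC)c2)C1 | intermediate |
| 6 | (3R,4R)-trans-α-methyl-β-benzyl lactone | O=C1OC[C@H](Cc2cc(OC)c(OCc3ccccc3)c(OC)c2)[C@H]1C | intermediate |
| 7 | 1-(benzyloxy)-4-bromo-2-methoxybenzene | COc1cc(Br)ccc1OCc1ccccc1 | starting material |
| 8 | (3R,4R)-2-aryl hemiketal (C2 mixture) | COc1cc(C2(O)OC[C@H](Cc3cc(OC)c(OCc4ccccc4)c(OC)c3)[C@H]2C)ccc1OCc1ccccc1 | intermediate |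
| 9 | (2R,3R,4R)-bis-O-benzyl tetrahydrofuran | COc1cc([C@@H]2OC[C@H](Cc3cc(OC)c(OCc4ccccc4)c(OC)c3)[C@H]2C)ccc1OCc1ccccc1 | intermediate |
| 10 | CID53359708 | COc1cc([C@@H]2OC[C@H](Cc3cc(OC)c(O)c(OC)c3)[C@H]2C)ccc1O | target |

## Summary

**Total step count:** 7
**Longest linear sequence:** 7 (1 → 3 → 4 → 5 → 6 → 8 → 9 → 10)

**Steps most likely to fail, with fallbacks**

1. **Step 6.**
   - Risks: insufficient C2 selectivity; BF3-induced ionisation of the product followed by Friedel–Crafts closure onto the activated syringyl ring (aryltetralin); over-reduction to ArCH2.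
   - Fallback: switch from C–H to C–O bond formation. Reduce 8, through its keto tautomer, with LiAlH4 to the 1-aryl-1,4-diol. Then close the ring by catalytic CSA cycloetherification through the p-alkoxybenzyl cation, which equilibrates to the 2,3-trans ether.
2. **Step 7.**
   - Risk: competing hydrogenolysis of the ring benzylic C2–O bond, giving the seco product.
   - Fallback: change the protecting-group plan. Debenzylate at lactone 6, where no labile ring ether exists, and re-protect the phenol as the TBS ether. Use TBS-protected 4-bromoguaiacol in step 5 and finish with TBAF/AcOH instead of hydrogenation.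
3. **Step 5.**
   - Risks: enolisation of the α-branched lactone by ArLi (recovered or epimerised 6), or double addition.
   - Fallback: open 6 with MeNH(OMe)·HCl/AlMe3 to the Weinreb amide and silylate the primary alcohol. Add ArLi to obtain the ketone cleanly. Desilylation then regenerates hemiketal 8 for step 6.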